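## Analysis of the target

Ombuin 3-O-sulfate is a flavonol: a chromen-4-one (benzo ring A fused to pyranone ring C) with an aryl ring B on C2. Ring A carries a hydroxyl at C5, hydrogen-bonded to the C4 carbonyl, and a methoxy group at C7. Ring B carries a hydroxyl at C3' and a methoxy group at C4', and the enolic oxygen on C3 bears the hydrogen sulfate. The molecule has no stereocentre and no stereogenic axis, so it is achiral; the only stereochemical element in the route is the geometry of one alkene intermediate. The sulfate monoester is the sensitive group: it is ionic, cleaved by acid and incompatible with Lewis acids, so it has to be introduced late and followed only by neutral chemistry. The difficulty is therefore not the skeleton but the five oxygens: two stay methylated, two end as free phenols and one is sulfated. The 3-OH and the 3'-OH would both react with a sulfur trioxide donor, so the 3'-oxygen must stay masked through the sulfation and its mask must come off without acid. The strategy rests on ring A: C4a lies between C8a (which carries O1) and C5 (which carries oxygen) and is para to the C7 methoxy group. In a 3,5-dimethoxyphenyl ether of O1 the two carbons ortho to the ether oxygen are therefore activated by all three oxygens and are equivalent by symmetry. The C4–C4a bond can thus be made by acylation with only one possible regiochemical outcome, and the C4 carbonyl formed in that step later directs the cleavage of the 5-O-methyl group.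

## Retrosynthetic reasoning

**13 to 12.** The last bond cut is the benzyl–oxygen bond at C3'. Target 13 is traced back to its 3'-O-benzyl ether 12, because hydrogenolysis is neutral and leaves a sulfate monoester untouched. Keeping this benzyl group until the end removes the 3'-OH from the competition for the sulfating agent.

**12 to 11.** The S–O bond at C3 is cut next. In diol 11 (3'-O-benzylombuin) only the 3-OH and the 5-OH are free, and the 5-OH is tied up in its hydrogen bond to C4=O, so the forward sulfation has only one reactive hydroxyl to find.

**11 to 10.** Diol 11 is traced back to chromone 10, which carries a benzyl ether on O3, a methyl ether on O5 and the benzyl ether on O3'. The two bonds cut are O5–CH3 and O3–CH2Ph. Both oxygens flank the C4 carbonyl, so a chelating Lewis acid can activate them while the ethers at C7, C3' and C4' have no such partner. The forward step has to exploit exactly this difference.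

**10 to 8 (key disconnection).** The C4–C4a bond of 10 is cut. This opens ring C and gives acrylic acid 8, in which C2 already carries ring B and the aryl ether oxygen O1, C3 carries its oxygen as a benzyl enol ether, and C4 is the carboxyl carbon. Cutting here and not at O1–C2 or C2–C3 means that ring A comes from a symmetric phenol, that no regioisomer can arise, and that the C3 oxygen never has to be introduced into a finished chromone. The forward reaction must acylate the ring carbon ortho to the ether oxygen through an activated acyl derivative 9, without losing the benzyl enol ether.

**8 to 7.** Acid 8 comes from its methyl ester 7 by cleavage of the ester; the ester is needed because the preceding steps run in base.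

**7 to 4 and 5.** In ester 7 the C2–O(aryl) bond and the enol O–benzyl bond are cut. This leads to chloro keto ester 4 and 3,5-dimethoxyphenol 5 through the aryloxy keto ester 6. The forward sequence is a displacement of chloride by the phenoxide and then O-benzylation of the enolate of 6. That enolate should not be protonated and isolated, because the free ketone next to so electron-rich an aryl ether would close to a benzofuran.

**4 to 1 and 2.** The C2–C3 bond of 4 is cut (flavone numbering). Aldehyde 1 supplies ring B and C2, and methyl dichloroacetate 2 supplies C3 and C4 at the right oxidation level, through chloroglycidic ester 3. This single condensation replaces a longer arylpyruvate synthesis followed by halogenation.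

## Alternatives that were turned down

**Alternative 1:** Ring A is disconnected at C4a–C5 and built from an open chain. In the forward direction the tetraketide ester A1 is folded by base so that the methylene next to the cinnamoyl ketone attacks the ester carbon, giving the phloroglucinol chalcone A2. In its favour, the 5-oxygen appears as a free hydroxyl, so no demethylation is needed; on this point it is stronger than the chosen route. Against it, A1 has three acidic methylenes and four electrophilic carbonyls. Without an enzyme to hold the chain, lactonisation to a 4-hydroxypyranone and aldol closures at other positions compete with the wanted Claisen closure. A1 itself has to be assembled by stepwise polyanion acylation. After A2 the route still lacks ring C and the C3 oxygen, the 7-OH must be methylated selectively, and oxidative closure of chalcones with two ortho oxygens tends to give aurones. The chosen route starts from ring A ready-made; its key step forms one bond but leaves the full skeleton with all five oxygens in place, in about half the steps.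

**Alternative 2:** The O1–C2 bond is disconnected. In the forward step iodine monochloride activates the alkyne of ynone A3, one of the two equivalent benzyloxy oxygens closes the ring 6-endo, benzyl chloride is lost and iodine ends on C3, giving 3-iodochromone A4. In its favour, this cyclisation is mild and its ring-closure mode is well defined. The symmetric 2,6-dibenzyloxy ring leaves the 5-oxygen as a benzyl ether and the 7-oxygen as the methyl ether, so the two are told apart without chelation chemistry. The later stages could keep every other oxygen benzylated while the 3-OH is sulfated. On both points it is stronger than the chosen route. Against it, C3 receives iodine instead of oxygen. Replacing iodine by hydroxyl at a carbon wedged between the carbonyl and ring B is an uncertain metal-mediated step and costs extra operations. Iodine monochloride is also an iodinating agent for the phloroglucinol-type ring of A3 and for ring B. A3 needs two fragments that must first be made. The chosen route pays with a chelation-controlled dealkylation, but carries the C3 oxygen from the first step and uses only commercial building blocks.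

**Alternative 3:** Three bonds of ring C are disconnected at once: C4a–C4, C4–C3 and O1–C2. In the forward step iodophenol A5, carbon monoxide and alkyne A6 are joined under palladium catalysis to flavone A7. It is the most convergent plan and forms the most bonds in one operation; on convergence it is stronger than the chosen route. Against it, A5 is an unsymmetrical phenol whose iodine sits between two oxygens. Putting the iodine there regioselectively is a problem in itself, and that crowded position slows oxidative addition and carbon monoxide insertion. The ynone formed on the way can also close 5-exo to an aurone. A7 has hydrogen at C3, so the oxygen would have to be added afterwards by oxidation of a molecule with two electron-rich rings. The chosen route has no such late oxidation and no regiochemical question on ring A, and it needs no pressurised gas.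

Key step: step 4

Assumption: the target has no stereocentre, so nothing has to be controlled for the single enantiomer asked for. The hydrogen sulfate is handled as its sodium salt, and the free acid drawn is its neutral form.

## Route

Step 1
Reactants: 1 3-benzyloxy-4-methoxybenzaldehyde (O-benzylisovanillin); 2 methyl dichloroacetate
Product: 4 methyl 3-(3-benzyloxy-4-methoxyphenyl)-3-chloro-2-oxopropanoate (racemic), via chloroglycidic ester 3 (not isolated)
Conditions: NaOMe (1.1 equiv), MeOH–Et2O, −10 °C → rt; brine work-up, used crude
Reagents that add atoms: none
Why: Darzens condensation of the aldehyde with the dichloroacetate anion gives the α-chloroglycidic ester 3, which opens by chloride shift to the benzylic carbon to give the 3-chloro-2-oxo ester; this is the usual entry to 3-aryl-3-chloropyruvates, and the one stereocentre formed is racemic and is removed in step 2.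

Step 2
Reactants: 4 methyl 3-(3-benzyloxy-4-methoxyphenyl)-3-chloro-2-oxopropanoate; 5 3,5-dimethoxyphenol
Product: 7 methyl (E)-2-benzyloxy-3-(3-benzyloxy-4-methoxyphenyl)-3-(3,5-dimethoxyphenoxy)acrylate, via aryloxy keto ester enolate 6 (not isolated)
Conditions: 5 (1.05 equiv), K2CO3 (2.5 equiv), DMF, 0 °C → rt; then BnBr (1.3 equiv), rt
Reagents that add atoms: benzyl bromide, BrCc1ccccc1
Why: Williamson-type SN2 displacement of an α-halo ketone by a phenoxide (the same type as the alkylation of phenols with 2-chloroacetoacetates), then O-alkylation of the enolate of 6, whose carbon terminus is fully substituted; the enolate should prefer the geometry with the aryl group trans to the ester, as in arylpyruvate enols, which leads to the E enol ether, and keeping 6 as its enolate avoids acid-induced closure to a benzofuran.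

Step 3
Reactants: 7 methyl (E)-2-benzyloxy-3-(3-benzyloxy-4-methoxyphenyl)-3-(3,5-dimethoxyphenoxy)acrylate
Product: 8 (E)-2-benzyloxy-3-(3-benzyloxy-4-methoxyphenyl)-3-(3,5-dimethoxyphenoxy)acrylic acid
Conditions: LiOH·H2O (3 equiv), THF–MeOH–H2O, rt → 40 °C; then cold 1 M HCl to pH 3–4
Reagents that add atoms: lithium hydroxide (supplies the carboxyl oxygen), [Li+].[OH-]
Why: Saponification of a methyl ester by acyl–oxygen cleavage; the carboxylate formed is no longer an acceptor for addition–elimination at C3, and the mild acidification leaves the enol ether intact.

Step 4
Reactants: 8 (E)-2-benzyloxy-3-(3-benzyloxy-4-methoxyphenyl)-3-(3,5-dimethoxyphenoxy)acrylic acid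
Product: 10 3-benzyloxy-2-(3-benzyloxy-4-methoxyphenyl)-5,7-dimethoxychromen-4-one, via acyl trifluoroacetate 9 (not isolated)
Conditions: (CF3CO)2O (3 equiv), CH2Cl2 (0.02 M), 0 °C → rt; aq. NaHCO3
Reagents that add atoms: none
Why: The acid is converted into the mixed anhydride 9, which reacts as such or ionises to an acylium ion delocalised over the enol ether (ketene–oxocarbenium form); the ring carbon ortho to the ether oxygen, activated by that oxygen, by the ortho methoxy and by the para methoxy group, attacks the acyl carbon, and proton loss from the Wheland intermediate gives the chromone. The closest known reaction type is the acid-mediated cyclisation of β-aryloxyacrylic and β-aryloxycinnamic acids to chromones and flavones (Ruhemann-type intramolecular Friedel–Crafts acylation), here run with an anhydride activator as in other acylations of phloroglucinol ethers. Ring C closes in a 6-exo-trig mode on the anhydride carbonyl (6-exo-dig if the free acylium ion is the electrophile), forming the C4–C4a bond. No stereocentre is formed. Regioselectivity on ring A needs no control because the two ortho carbons are equivalent, and the carbon para to the ether oxygen can only react intermolecularly, which the dilution suppresses. Closure to a five-membered ring at C3 is excluded because C3 is a benzyl enol ether and not a ketone, so the acyl carbon is the only electrophile. The E geometry places the acyl group beside the aryloxy group and away from ring B; a Z isomer could only close onto the less nucleophilic ring B to an indenone, and the delocalised acylium ion lowers the C2–C3 rotation barrier so that it should drain through the E form. The benzyl ethers should survive because no strong Lewis acid is present.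

Step 5
Reactants: 10 3-benzyloxy-2-(3-benzyloxy-4-methoxyphenyl)-5,7-dimethoxychromen-4-one
Product: 11 2-(3-benzyloxy-4-methoxyphenyl)-3,5-dihydroxy-7-methoxychromen-4-one (3'-O-benzylombuin)
Conditions: MgI2·OEt2 (6 equiv), PhMe, 80 °C; then aq. Na2S2O3, 1 M HCl
Reagents that add atoms: none
Why: Chelation-controlled dealkylation ortho to a carbonyl group by magnesium iodide: Mg(II) bound between C4=O and O5 (six-membered chelate) or O3 (five-membered chelate) activates these ethers for SN2 attack of iodide at the methyl and benzyl carbons, while the ethers at C7, C3' and C4' have no carbonyl partner and should stay.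

Step 6
Reactants: 11 2-(3-benzyloxy-4-methoxyphenyl)-3,5-dihydroxy-7-methoxychromen-4-one
Product: 12 2-(3-benzyloxy-4-methoxyphenyl)-5-hydroxy-7-methoxy-4-oxochromen-3-yl hydrogen sulfate (3'-O-benzylombuin 3-O-sulfate; isolated as the sodium salt)
Conditions: SO3·pyridine (3 equiv), pyridine, rt → 40 °C; then aq. NaHCO3, reversed-phase purification
Reagents that add atoms: sulfur trioxide–pyridine complex, O=S(=O)([O-])[n+]1ccccc1
Why: O-Sulfation of a hydroxyl group with a sulfur trioxide–amine complex; the 5-OH is held in a strong hydrogen bond to C4=O and is the least reactive hydroxyl of a flavonol, so the enolic 3-OH is the only site expected to react, and the basic medium protects the sulfate once formed.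

Step 7
Reactants: 12 2-(3-benzyloxy-4-methoxyphenyl)-5-hydroxy-7-methoxy-4-oxochromen-3-yl hydrogen sulfate (sodium salt)
Product: 13 ombuin 3-O-sulfate, 5-hydroxy-2-(3-hydroxy-4-methoxyphenyl)-7-methoxy-4-oxochromen-3-yl hydrogen sulfate
Conditions: H2 (1 atm), 10% Pd/C, MeOH–THF, rt; filtration; free acid by brief H+ ion exchange at 0 °C if required
Reagents that add atoms: none
Why: Hydrogenolysis of an aryl benzyl ether under neutral conditions; a sulfate monoester salt is inert to hydrogen on palladium, and the tetrasubstituted, conjugated C2=C3 bond of a flavonol should not be reduced at atmospheric pressure.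

## Compound list

1 | 3-benzyloxy-4-methoxybenzaldehyde | COc1ccc(C=O)cc1OCc1ccccc1 | starting material
2 | methyl dichloroacetate | COC(=O)C(Cl)Cl | starting material
3 | methyl 2-chloro-3-(3-benzyloxy-4-methoxyphenyl)oxirane-2-carboxylate (racemic, both diastereomers) | COC(=O)C1(Cl)OC1c1ccc(OC)c(OCc2ccccc2)c1 | intermediate (not isolated)
4 | methyl 3-(3-benzyloxy-4-methoxyphenyl)-3-chloro-2-oxopropanoate (racemic) | COC(=O)C(=O)C(Cl)c1ccc(OC)c(OCc2ccccc2)c1 | intermediate
5 | 3,5-dimethoxyphenol | COc1cc(O)cc(OC)c1 | starting material
6 | methyl 3-(3-benzyloxy-4-methoxyphenyl)-3-(3,5-dimethoxyphenoxy)-2-oxopropanoate (present as its potassium enolate) | COC(=O)C(=O)C(Oc1cc(OC)cc(OC)c1)c1ccc(OC)c(OCc2ccccc2)c1 | intermediate (not isolated)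
7 | methyl (E)-2-benzyloxy-3-(3-benzyloxy-4-methoxyphenyl)-3-(3,5-dimethoxyphenoxy)acrylate | COc1cc(OC)cc(O/C(c2ccc(OC)c(OCc3ccccc3)c2)=C(/OCc2ccccc2)C(=O)OC)c1 | intermediate
8 | (E)-2-benzyloxy-3-(3-benzyloxy-4-methoxyphenyl)-3-(3,5-dimethoxyphenoxy)acrylic acid | COc1cc(OC)cc(O/C(c2ccc(OC)c(OCc3ccccc3)c2)=C(/OCc2ccccc2)C(=O)O)c1 | intermediate
9 | (E)-2-benzyloxy-3-(3-benzyloxy-4-methoxyphenyl)-3-(3,5-dimethoxyphenoxy)acryloyl trifluoroacetate | COc1cc(OC)cc(O/C(c2ccc(OC)c(OCc3ccccc3)c2)=C(/OCc2ccccc2)C(=O)OC(=O)C(F)(F)F)c1 | intermediate (not isolated)
10 | 3-benzyloxy-2-(3-benzyloxy-4-methoxyphenyl)-5,7-dimethoxychromen-4-one | COc1cc(OC)c2c(=O)c(OCc3ccccc3)c(-c3ccc(OC)c(OCc4ccccc4)c3)oc2c1 | intermediate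
11 | 2-(3-benzyloxy-4-methoxyphenyl)-3,5-dihydroxy-7-methoxychromen-4-one | COc1cc(O)c2c(=O)c(O)c(-c3ccc(OC)c(OCc4ccccc4)c3)oc2c1 | intermediate
12 | 2-(3-benzyloxy-4-methoxyphenyl)-5-hydroxy-7-methoxy-4-oxochromen-3-yl hydrogen sulfate | COc1cc(O)c2c(=O)c(OS(=O)(=O)O)c(-c3ccc(OC)c(OCc4ccccc4)c3)oc2c1 | intermediate
13 | ombuin 3-O-sulfate | COc1cc(O)c2c(=O)c(OS(=O)(=O)O)c(-c3ccc(OC)c(O)c3)oc2c1 | target

## Step count and least certain steps

Total step count: 7. Longest linear sequence: 7 steps (from 1; compounds 2 and 5 enter in steps 1 and 2).

**Step 4 (key step).** The most likely failure is acid-induced breakdown before the ring closes. Protonation of the electron-rich alkene at C3 can lead to loss of the benzyl enol ether or of the aryl vinyl ether. The released benzyl cation would alkylate ring A. Once the enol ether is lost, the free C3 ketone can be attacked by ring A to give a benzofuran. A second risk is that a share of Z isomer closes onto ring B to an indenone, if rotation about C2–C3 is slower than expected. The fallback replaces the electrophilic closure by an anionic one on the same bond. It sets out from 4 and 5 and returns at 10. Phenol 5 is brominated with N-bromosuccinimide at low temperature, and 2-bromo-3,5-dimethoxyphenol F1 is separated from its 4-bromo isomer. F1 is carried through the conditions of step 2 with 4 to give methyl (E)-2-benzyloxy-3-(3-benzyloxy-4-methoxyphenyl)-3-(2-bromo-3,5-dimethoxyphenoxy)acrylate F2. Bromine–lithium exchange on F2 (n-BuLi, THF, −100 °C) gives an aryllithium that attacks the ester carbonyl in a Parham-type cyclisation and should give 10 after loss of methoxide. No acid is involved and the site of ring closure is fixed by the bromine.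

**Step 2.** Chloro keto ester 4 is about as acidic as the phenol, so part of it sits as an unreactive chloro enolate and can condense with itself. The phenoxide is ambident and may alkylate at carbon. The benzylation of 6 may go partly to carbon or to the Z enol ether. The fallback reverses the order of the two C–O bond formations; it sets out from 4 and returns at 7. The enolate of 4 is O-benzylated first (K2CO3, BnBr, DMF) to methyl (E)-2-benzyloxy-3-(3-benzyloxy-4-methoxyphenyl)-3-chloroacrylate F3. The chloride of F3 is then replaced by the phenoxide of 5 in an addition–elimination at the vinylic carbon (Cs2CO3, DMSO, 80 °C, with CuI and N,N-dimethylglycine if the uncatalysed reaction is slow). This is the way β-chlorocinnamates are converted into β-aryloxycinnamates, and no enolisable aryloxy ketone is formed.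

**Step 5.** The five-membered chelate at O3 is weaker than the six-membered one at O5, so the C3 benzyl ether may be cleaved incompletely. Conversely, weak chelation between the neighbouring oxygens on ring B could cost the 3'-benzyl group or the 4'-methyl group. The fallback gives up the protecting-group differentiation; it sets out from 10 and returns at 13. Boron trichloride with pentamethylbenzene as cation scavenger (CH2Cl2, −78 → 0 °C) removes both benzyl groups and the chelated 5-O-methyl group to give ombuin F4. Excess sulfur trioxide–trimethylamine with K2CO3 in DMF converts F4 into ombuin 3,3'-di-O-sulfate F5. An aryl sulfatase in acetate buffer then hydrolyses the phenolic 3'-sulfate of F5. Such enzymes accept phenol sulfates but not the enol sulfate at C3 of a flavonol, so this should leave 13.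

**Step 6.** The enolic 3-OH is hindered by ring B and weakly hydrogen-bonded to the carbonyl, so sulfation may be slow. Forcing it brings the 5-OH into play, and the product can lose the sulfate on an acidic work-up. The fallback introduces the sulfate as a neutral, protected diester; it sets out from 11 and returns at 12. Treating 11 with 2,2,2-trichloroethyl chlorosulfate, triethylamine and DMAP in THF gives the chromatographable 2-(3-benzyloxy-4-methoxyphenyl)-5-hydroxy-7-methoxy-4-oxochromen-3-yl 2,2,2-trichloroethyl sulfate F6. Reductive removal of the trichloroethyl group from F6 with zinc and ammonium formate in methanol gives 12 as its ammonium salt.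

## Further compounds

F1 | step 4 | 2-bromo-3,5-dimethoxyphenol | COc1cc(O)c(Br)c(OC)c1
F2 | step 4 | methyl (E)-2-benzyloxy-3-(3-benzyloxy-4-methoxyphenyl)-3-(2-bromo-3,5-dimethoxyphenoxy)acrylate | COc1cc(OC)c(Br)c(O/C(c2ccc(OC)c(OCc3ccccc3)c2)=C(/OCc2ccccc2)C(=O)OC)c1
F3 | step 2 | methyl (E)-2-benzyloxy-3-(3-benzyloxy-4-methoxyphenyl)-3-chloroacrylate | COC(=O)/C(OCc1ccccc1)=C(\Cl)c1ccc(OC)c(OCc2ccccc2)c1
F4 | step 5 | ombuin, 3,5-dihydroxy-2-(3-hydroxy-4-methoxyphenyl)-7-methoxychromen-4-one | COc1cc(O)c2c(=O)c(O)c(-c3ccc(OC)c(O)c3)oc2c1
F5 | step 5 | ombuin 3,3'-di-O-sulfate | COc1cc(O)c2c(=O)c(OS(=O)(=O)O)c(-c3ccc(OC)c(OS(=O)(=O)O)c3)oc2c1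
F6 | step 6 | 2-(3-benzyloxy-4-methoxyphenyl)-5-hydroxy-7-methoxy-4-oxochromen-3-yl 2,2,2-trichloroethyl sulfate | COc1cc(O)c2c(=O)c(OS(=O)(=O)OCC(Cl)(Cl)Cl)c(-c3ccc(OC)c(OCc4ccccc4)c3)oc2c1
A1 | alternative 1 | methyl (E)-9-(3-benzyloxy-4-methoxyphenyl)-3,5,7-trioxonon-8-enoate | COC(=O)CC(=O)CC(=O)CC(=O)/C=C/c1ccc(OC)c(OCc2ccccc2)c1
A2 | alternative 1 | (E)-3-(3-benzyloxy-4-methoxyphenyl)-1-(2,4,6-trihydroxyphenyl)prop-2-en-1-one | COc1ccc(/C=C/C(=O)c2c(O)cc(O)cc2O)cc1OCc1ccccc1
A3 | alternative 2 | 1-(2,6-dibenzyloxy-4-methoxyphenyl)-3-(3-benzyloxy-4-methoxyphenyl)prop-2-yn-1-one | COc1cc(OCc2ccccc2)c(C(=O)C#Cc2ccc(OC)c(OCc3ccccc3)c2)c(OCc2ccccc2)c1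
A4 | alternative 2 | 5-benzyloxy-2-(3-benzyloxy-4-methoxyphenyl)-3-iodo-7-methoxychromen-4-one | COc1cc(OCc2ccccc2)c2c(=O)c(I)c(-c3ccc(OC)c(OCc4ccccc4)c3)oc2c1
A5 | alternative 3 | 3-benzyloxy-2-iodo-5-methoxyphenol | COc1cc(O)c(I)c(OCc2ccccc2)c1
A6 | alternative 3 | 2-benzyloxy-4-ethynyl-1-methoxybenzene | C#Cc1ccc(OC)c(OCc2ccccc2)c1
A7 | alternative 3 | 5-benzyloxy-2-(3-benzyloxy-4-methoxyphenyl)-7-methoxychromen-4-one | COc1cc(OCc2ccccc2)c2c(=O)cc(-c3ccc(OC)c(OCc4ccccc4)c3)oc2c1
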